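## Retrosynthetic overview

- Target 22 ⇒ bis-silyl ether 21 ⇒ (one flask) ethynyl oxirane 9 + pentaenyl boronate 19: the C2(ring B)–C11(chain) bond is formed by a syn-SN2' alkenylation of the propargylic oxirane, and the resulting α-allenol is cycloisomerised in the same flask to close ring B.
- Enabling feature: in ring B the array O1–C7a(quaternary, methyl-bearing)–C3a=C3–C2(H) is the cycloisomer of an α-allenol C7a(OH)–C3a=C3=C2(H), which is the SN2' product of a C3a–C7a oxirane carrying an ethynyl group on C3a; the oxirane configuration is relayed centre → allene axis → C2.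
- 9 ⇐ (−)-actinol 1 (chiral pool: ring A with its carbinol centre) via enol triflate, methoxycarbonylation, reduction, Sharpless epoxidation (sets the future C3a/C7a), oxidation and alkyne homologation.
- 19 ⇐ C10 dialdehyde 12 + butynylphosphonate 11 (Horner–Wadsworth–Emmons), then reduction, silylation, hydrozirconation–iodination and borylation.
- Ring order: ring A (from 1) → temporary oxirane (step 5) → ring B (step 14); both silyl ethers are removed last.

Key step: step 14

Assumption: (−)-actinol 1 and the all-E C10 dialdehyde 12 are taken as purchasable single isomers. Ring A is the cyclohexane and ring B the 2,5-dihydrofuran; benzofuran locants are used for the bicycle and dodecapentaenol locants for the chain.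

## Route

Step 1
Reactants: 1 (−)-actinol
Product: 2 (4R,6R)-4-[(tert-butyldimethylsilyl)oxy]-2,2,6-trimethylcyclohexan-1-one
Conditions: TBSCl, imidazole, DMF, 23 °C
Reagents that add atoms: tert-butyldimethylsilyl chloride, CC(C)(C)[Si](C)(C)Cl
Why: Imidazole-promoted silyl ether formation on the only hydroxyl; no stereocentre is touched.

Step 2
Reactants: 2 silyl ether of actinol
Product: 4 (4R)-4-[(tert-butyldimethylsilyl)oxy]-2,6,6-trimethylcyclohex-1-en-1-yl trifluoromethanesulfonate, via lithium enolate 3 (not isolated)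
Conditions: LiN(i-Pr)2, THF, −78 °C; then PhNTf2, −78 → 0 °C
Reagents that add atoms: N-phenylbis(trifluoromethanesulfonimide), O=S(=O)(N(c1ccccc1)S(=O)(=O)C(F)(F)F)C(F)(F)F
Why: Only one α-carbon carries hydrogen, so a single tetrasubstituted enolate forms and is O-triflated (enol triflate formation); the methyl-bearing stereocentre is deliberately erased.

Step 3
Reactants: 4 enol triflate
Product: 5 methyl (4R)-4-[(tert-butyldimethylsilyl)oxy]-2,6,6-trimethylcyclohex-1-ene-1-carboxylate
Conditions: Pd(OAc)2 (cat.), PPh3, NEt3, CO (1 atm), MeOH/DMF, 70 °C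
Reagents that add atoms: carbon monoxide, [C-]#[O+]; methanol, CO
Why: Palladium-catalysed alkoxycarbonylation of a vinyl triflate (oxidative addition, CO insertion, methanolysis), which leaves the silyl ether intact.

Step 4
Reactants: 5 methyl ester
Product: 6 {(4R)-4-[(tert-butyldimethylsilyl)oxy]-2,6,6-trimethylcyclohex-1-en-1-yl}methanol
Conditions: i-Bu2AlH, CH2Cl2, −78 → 0 °C; aqueous potassium sodium tartrate
Reagents that add atoms: none
Why: 1,2-Reduction of the conjugated ester by the aluminium hydride gives the allylic alcohol needed to direct the epoxidation.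

Step 5
Reactants: 6 allylic alcohol
Product: 7 {(1R,4S,6R)-4-[(tert-butyldimethylsilyl)oxy]-2,2,6-trimethyl-7-oxabicyclo[4.1.0]heptan-1-yl}methanol (oxirane anti to the silyloxy group)
Conditions: Ti(Oi-Pr)4 (0.3 equiv), D-(−)-diethyl tartrate (0.36 equiv), t-BuOOH, 4 Å MS, CH2Cl2, −20 °C
Reagents that add atoms: tert-butyl hydroperoxide, CC(C)(C)OO
Why: Katsuki–Sharpless asymmetric epoxidation, in which the titanium–D-(−)-tartrate complex should deliver oxygen to the alkene face anti to the C4 silyloxy group (reagent control through the allylic alcohol), setting both oxirane carbons and hence the future C7a.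

Step 6
Reactants: 7 epoxy alcohol
Product: 8 (1S,4S,6R)-4-[(tert-butyldimethylsilyl)oxy]-2,2,6-trimethyl-7-oxabicyclo[4.1.0]heptane-1-carbaldehyde
Conditions: (n-Pr4N)RuO4 (cat.), N-methylmorpholine N-oxide, 4 Å MS, CH2Cl2, 23 °C
Reagents that add atoms: none
Why: Ley–Griffith oxidation under neutral conditions; the aldehyde has no α-hydrogen, so nothing can epimerise and the oxirane survives.

Step 7
Reactants: 8 epoxy aldehyde
Product: 9 tert-butyl{[(1R,4S,6R)-1-ethynyl-2,2,6-trimethyl-7-oxabicyclo[4.1.0]heptan-4-yl]oxy}dimethylsilane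
Conditions: dimethyl (1-diazo-2-oxopropyl)phosphonate, K2CO3, MeOH, 0 → 23 °C
Reagents that add atoms: dimethyl (1-diazo-2-oxopropyl)phosphonate, CC(=O)C(=[N+]=[N-])P(=O)(OC)OC
Why: Seyferth–Gilbert homologation with the Ohira–Bestmann reagent (diazomethylphosphonate anion formed in the flask, then alkylidene-carbene 1,2-shift) gives the terminal alkyne under base mild enough for the quaternary oxirane.

Step 8
Reactants: 10 1-bromobut-2-yne
Product: 11 diethyl but-2-yn-1-ylphosphonate
Conditions: P(OEt)3 (neat), 130 °C, distillation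
Reagents that add atoms: triethyl phosphite, CCOP(OCC)OCC
Why: Michaelis–Arbuzov reaction of a primary propargylic bromide.

Step 9
Reactants: 11 butynylphosphonate, 12 (2E,4E,6E)-2,7-dimethylocta-2,4,6-trienedial
Product: 14 (2E,4E,6E,8E)-2,7-dimethyldodeca-2,4,6,8-tetraen-10-ynal, via sodium phosphonate carbanion 13 (not isolated)
Conditions: NaN(SiMe3)2, THF, −78 °C; then cannulated into 12 (3 equiv), −78 → 0 °C; I2 (cat.), CH2Cl2, 23 °C
Reagents that add atoms: none
Why: Horner–Wadsworth–Emmons olefination through the α-carbon of the propargyl phosphonate anion, with excess dialdehyde to suppress double olefination and iodine equilibration to bring the new double bond to E.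

Step 10
Reactants: 14 tetraenynal
Product: 15 (2E,4E,6E,8E)-2,7-dimethyldodeca-2,4,6,8-tetraen-10-yn-1-ol
Conditions: NaBH4, MeOH/THF, 0 °C
Reagents that add atoms: none
Why: Borohydride 1,2-reduction of a polyenal (the retinal-to-retinol type), which leaves the polyene and the alkyne alone.

Step 11
Reactants: 15 tetraenynol
Product: 16 tert-butyl{[(2E,4E,6E,8E)-2,7-dimethyldodeca-2,4,6,8-tetraen-10-yn-1-yl]oxy}dimethylsilane
Conditions: TBSCl, imidazole, DMF, 0 → 23 °C
Reagents that add atoms: tert-butyldimethylsilyl chloride, CC(C)(C)[Si](C)(C)Cl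
Why: Silylation of the primary allylic alcohol so that the hydride and organometallic steps that follow meet no acidic hydrogen.

Step 12
Reactants: 16 silylated tetraenyne
Product: 18 tert-butyl{[(2E,4E,6E,8E,10E)-11-iodo-2,7-dimethyldodeca-2,4,6,8,10-pentaen-1-yl]oxy}dimethylsilane, via alkenylzirconocene chloride 17 (not isolated)
Conditions: Cp2Zr(H)Cl (1.5 equiv), THF, 23–40 °C, dark; then I2 (1 equiv per Zr), THF, −78 °C
Reagents that add atoms: iodine, II
Why: syn-Hydrozirconation with the Schwartz reagent should place zirconium on the less hindered, methyl-bearing alkyne carbon distal to the polyene, and iodinolysis of the carbon–zirconium bond with retention gives the alkenyl iodide with iodide trans to the chain.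

Step 13
Reactants: 18 pentaenyl iodide
Product: 19 tert-butyl{[(2E,4E,6E,8E,10Z)-2,7-dimethyl-11-(4,4,5,5-tetramethyl-1,3,2-dioxaborolan-2-yl)dodeca-2,4,6,8,10-pentaen-1-yl]oxy}dimethylsilane (boron trans to the chain; 10Z only by CIP priority)
Conditions: PdCl2(PPh3)2 (cat.), PPh3, KOPh, B2pin2, toluene, 50 °C
Reagents that add atoms: bis(pinacolato)diboron, CC1(C)OB(OC1(C)C)B1OC(C)(C)C(C)(C)O1
Why: Miyaura borylation of an alkenyl iodide proceeds with retention of geometry, and the weak base KOPh suppresses Suzuki homocoupling.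

Step 14
Reactants: 9 ethynyl oxirane, 19 pentaenyl boronate
Product: 21 tert-butyl{[(2E,4E,6E,8E,10E)-11-[(2R,6S,7aR)-6-{[tert-butyl(dimethyl)silyl]oxy}-4,4,7a-trimethyl-2,4,5,6,7,7a-hexahydro-1-benzofuran-2-yl]-2,7-dimethyldodeca-2,4,6,8,10-pentaen-1-yl]oxy}dimethylsilane, via syn-allenol 20 (not isolated)
Conditions: [Rh(OH)(cod)]2 (2.5 mol %), KOH (0.2 equiv), 19 (1.3 equiv), THF/H2O 20:1, 23 °C, dark, 9 added slowly; then AgNO3 (0.8 equiv), CaCO3, acetone/H2O, 23 °C, dark
Reagents that add atoms: none
Why: Proposed new method: the hydroxorhodium complex transmetalates boronate 19 to an alkenylrhodium (monovalent rhodium) that adds syn across the terminal alkyne of 9, with the alkenyl group going to the unsubstituted carbon and rhodium to the carbon next to the oxirane (oxygen-directed, the same 2,1-insertion as in rhodium-initiated acetylene polymerisation), and syn β-oxygen elimination then opens the oxirane to syn-allenol 20; the closest known reaction is the rhodium-catalysed syn-SN2' arylation of internal alkynyl oxiranes with arylboronic acids, here extended to an alkenyl boronate and a terminal alkyne, where fast intramolecular β-oxygen elimination is expected to outrun acetylide formation and a second insertion. This forms the C2(ring B)–C11(chain) bond and turns the oxirane centre at the future C3a into the allene axis (centre to axis). Silver nitrate then closes ring B by 5-endo-trig anti-oxymetalation and protodemetalation of the α-allenol (known silver and gold chemistry), which transfers the axis to the new C2 stereocentre with the chain trans to the C7a methyl, i.e. 2R. The selectivities needed are syn rather than anti SN2' (secured by the carbometalation/β-elimination pathway; zerovalent palladium would go anti and end in the C2 epimer), alkenyl transfer to the terminal alkyne carbon (sterics plus oxirane direction), retention of the boronate geometry (stereoretentive transmetalation) and no erosion of the allene axis before closure (buffered neutral medium, dark).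

Step 15
Reactants: 21 bis-silyl ether
Product: 22 (2E,4E,6E,8E,10E)-11-[(2R,6S,7aR)-6-hydroxy-4,4,7a-trimethyl-2,4,5,6,7,7a-hexahydro-1-benzofuran-2-yl]-2,7-dimethyldodeca-2,4,6,8,10-pentaen-1-ol
Conditions: n-Bu4NF, THF, 0 → 23 °C, dark
Reagents that add atoms: none
Why: Fluoride cleaves both silyl ethers under basic, acid-free conditions, so the acid-labile doubly allylic ring B ether and its C2 configuration should survive.

## Compound list

1 | (−)-actinol, (4R,6R)-4-hydroxy-2,2,6-trimethylcyclohexan-1-one | O=C1C(C)(C)C[C@H](O)C[C@H]1C | starting material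
2 | (4R,6R)-4-[(tert-butyldimethylsilyl)oxy]-2,2,6-trimethylcyclohexan-1-one | O=C1C(C)(C)C[C@H](O[Si](C)(C)C(C)(C)C)C[C@H]1C | intermediate
3 | lithium (4R)-4-[(tert-butyldimethylsilyl)oxy]-2,6,6-trimethylcyclohex-1-en-1-olate | CC1=C(O[Li])C(C)(C)C[C@H](O[Si](C)(C)C(C)(C)C)C1 | intermediate (not isolated)
4 | (4R)-4-[(tert-butyldimethylsilyl)oxy]-2,6,6-trimethylcyclohex-1-en-1-yl trifluoromethanesulfonate | CC1=C(OS(=O)(=O)C(F)(F)F)C(C)(C)C[C@H](O[Si](C)(C)C(C)(C)C)C1 | intermediate
5 | methyl (4R)-4-[(tert-butyldimethylsilyl)oxy]-2,6,6-trimethylcyclohex-1-ene-1-carboxylate | CC1=C(C(=O)OC)C(C)(C)C[C@H](O[Si](C)(C)C(C)(C)C)C1 | intermediate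
6 | {(4R)-4-[(tert-butyldimethylsilyl)oxy]-2,6,6-trimethylcyclohex-1-en-1-yl}methanol | CC1=C(CO)C(C)(C)C[C@H](O[Si](C)(C)C(C)(C)C)C1 | intermediate
7 | {(1R,4S,6R)-4-[(tert-butyldimethylsilyl)oxy]-2,2,6-trimethyl-7-oxabicyclo[4.1.0]heptan-1-yl}methanol | OC[C@]12C(C)(C)C[C@H](O[Si](C)(C)C(C)(C)C)C[C@@]1(C)O2 | intermediate
8 | (1S,4S,6R)-4-[(tert-butyldimethylsilyl)oxy]-2,2,6-trimethyl-7-oxabicyclo[4.1.0]heptane-1-carbaldehyde | O=C[C@]12C(C)(C)C[C@H](O[Si](C)(C)C(C)(C)C)C[C@@]1(C)O2 | intermediate
9 | tert-butyl{[(1R,4S,6R)-1-ethynyl-2,2,6-trimethyl-7-oxabicyclo[4.1.0]heptan-4-yl]oxy}dimethylsilane | C#C[C@]12C(C)(C)C[C@H](O[Si](C)(C)C(C)(C)C)C[C@@]1(C)O2 | intermediate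
10 | 1-bromobut-2-yne | CC#CCBr | starting material
11 | diethyl but-2-yn-1-ylphosphonate | CC#CCP(=O)(OCC)OCC | intermediate
12 | (2E,4E,6E)-2,7-dimethylocta-2,4,6-trienedial | CC(/C=O)=C\C=C\C=C(/C)C=O | starting material
13 | sodium 1-(diethoxyphosphoryl)but-2-yn-1-ide | CC#C[CH-]P(=O)(OCC)OCC.[Na+] | intermediate (not isolated)
14 | (2E,4E,6E,8E)-2,7-dimethyldodeca-2,4,6,8-tetraen-10-ynal | CC(/C=C/C#CC)=C\C=C\C=C(/C)C=O | intermediate
15 | (2E,4E,6E,8E)-2,7-dimethyldodeca-2,4,6,8-tetraen-10-yn-1-ol | CC(/C=C/C#CC)=C\C=C\C=C(/C)CO | intermediate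
16 | tert-butyl{[(2E,4E,6E,8E)-2,7-dimethyldodeca-2,4,6,8-tetraen-10-yn-1-yl]oxy}dimethylsilane | CC(/C=C/C#CC)=C\C=C\C=C(/C)CO[Si](C)(C)C(C)(C)C | intermediate
17 | chlorobis(cyclopentadienyl){(2E,4E,6E,8E,10E)-12-[(tert-butyldimethylsilyl)oxy]-6,11-dimethyldodeca-2,4,6,8,10-pentaen-2-yl}zirconium | CC(/C=C/C=C(\C)[Zr](Cl)(C1C=CC=C1)C1C=CC=C1)=C\C=C\C=C(/C)CO[Si](C)(C)C(C)(C)C | intermediate (not isolated)
18 | tert-butyl{[(2E,4E,6E,8E,10E)-11-iodo-2,7-dimethyldodeca-2,4,6,8,10-pentaen-1-yl]oxy}dimethylsilane | CC(/C=C/C=C(\C)I)=C\C=C\C=C(/C)CO[Si](C)(C)C(C)(C)C | intermediate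
19 | tert-butyl{[(2E,4E,6E,8E,10Z)-2,7-dimethyl-11-(4,4,5,5-tetramethyl-1,3,2-dioxaborolan-2-yl)dodeca-2,4,6,8,10-pentaen-1-yl]oxy}dimethylsilane | CC(/C=C/C=C(\C)B1OC(C)(C)C(C)(C)O1)=C\C=C\C=C(/C)CO[Si](C)(C)C(C)(C)C | intermediate
20 | (1R,5S)-5-[(tert-butyldimethylsilyl)oxy]-2-[(3E,5E,7E,9E,11E)-13-[(tert-butyldimethylsilyl)oxy]-3,7,12-trimethyltrideca-1,3,5,7,9,11-hexaen-1-ylidene]-1,3,3-trimethylcyclohexan-1-ol, (S)-configured allene axis (chain on the face of the tertiary hydroxyl) | CC(/C=C/C=C(\C)C([H])=[C@]=C1C(C)(C)C[C@H](O[Si](C)(C)C(C)(C)C)C[C@@]1(C)O)=C\C=C\C=C(/C)CO[Si](C)(C)C(C)(C)C | intermediate (not isolated)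
21 | tert-butyl{[(2E,4E,6E,8E,10E)-11-[(2R,6S,7aR)-6-{[tert-butyl(dimethyl)silyl]oxy}-4,4,7a-trimethyl-2,4,5,6,7,7a-hexahydro-1-benzofuran-2-yl]-2,7-dimethyldodeca-2,4,6,8,10-pentaen-1-yl]oxy}dimethylsilane | CC(/C=C/C=C(\C)[C@H]1C=C2C(C)(C)C[C@H](O[Si](C)(C)C(C)(C)C)C[C@@]2(C)O1)=C\C=C\C=C(/C)CO[Si](C)(C)C(C)(C)C | intermediate
22 | (2E,4E,6E,8E,10E)-11-[(2R,6S,7aR)-6-hydroxy-4,4,7a-trimethyl-2,4,5,6,7,7a-hexahydro-1-benzofuran-2-yl]-2,7-dimethyldodeca-2,4,6,8,10-pentaen-1-ol | CC(/C=C/C=C(\C)[C@H]1C=C2C(C)(C)C[C@H](O)C[C@@]2(C)O1)=C\C=C\C=C(/C)CO | target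

## Step count and risks

Total steps: 15. Longest linear sequence: 9 steps (1 → 22 through steps 1–7, 14 and 15); the chain branch contributes steps 8–13.

Steps most likely to fail:

Step 14 (Proposed new method). The rhodium alkenyl may be lost to acetylide formation, alkyne oligomerisation or protodeboronation before it carbometalates the terminal alkyne, and the allene axis may erode during the silver-mediated closure. The fallback uses known reactions and sets out from 9 and 18. Sonogashira coupling (PdCl2(PPh3)2, CuI, i-Pr2NH, THF, 23 °C) joins the same two carbons as an sp–sp2 bond and gives the internal alkynyl oxirane F1. Formate hydrogenolysis catalysed by zerovalent palladium (Pd2(dba)3·CHCl3, n-Bu3P, HCO2H, NEt3, THF, 23–40 °C) then delivers hydride anti to the oxirane in the SN2' sense. Because hydrogen enters anti, the chain ends up on the oxirane-oxygen face, which is the same allenol 20. The route is rejoined at 20, and the AgNO3/CaCO3 closure gives 21.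

Step 12. Hydrozirconation may occur at the wrong alkyne carbon or on the polyene, and iodine may isomerise or add to the pentaene during iodinolysis. The fallback sets out from 16 and comes back at 19, bypassing 18. It is a copper-catalysed formal hydroboration (CuCl, P(p-tol)3, NaOt-Bu, B2pin2, MeOH, THF, 23 °C): syn-borylcupration puts boron on the methyl-bearing carbon and copper on the carbon conjugated to the polyene, and methanol protonates the carbon–copper bond.

Step 5. Oxygen transfer to the hindered tetrasubstituted alkene may be slow or poorly face-selective.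

Further compounds
F1 | step 14 | tert-butyl{[(2E,4E,6E,8E,10E)-13-[(1R,4S,6R)-4-{[tert-butyl(dimethyl)silyl]oxy}-2,2,6-trimethyl-7-oxabicyclo[4.1.0]heptan-1-yl]-2,7,11-trimethyltrideca-2,4,6,8,10-pentaen-12-yn-1-yl]oxy}dimethylsilane | CC(/C=C/C=C(\C)C#C[C@]12C(C)(C)C[C@H](O[Si](C)(C)C(C)(C)C)C[C@@]1(C)O2)=C\C=C\C=C(/C)CO[Si](C)(C)C(C)(C)C
F0 | step 12 | none | none
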